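**Retrosynthetic overview**
- The target is released twice from one C2-symmetric bis-isoflavan by hydrogenolysis of a p-xylylene linker, which also protects both 7-OH groups.
- The C2–OH groups are removed by ionic hydrogenation of a bis-lactol.
- C3–C1' bonds: enamine addition of the lactol aldehydes to a masked o-benzoquinone made from 2,3,6-trimethoxyphenol. This aryl-cation equivalent delivers the 2'-OMe/3'-OH pattern without protection and sets (3S).
- C4–C4a and O1–C2 bonds: Friedel–Crafts/hemiacetalisation of the tethered bis-phenol with acrolein.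
- Ring order: both benzene rings are bought; the two pyran rings are closed together in step 4; no other ring is made.

Assumption: compounds 1, 2, 4 and 9 are bought; the descriptor of the given SMILES is (3S).

**Step 1**
Reactants: 1 2-methoxyresorcinol (two molecules end up in the product); 2 1,4-bis(bromomethyl)benzene
Product: 3 1,4-bis[(3-hydroxy-2-methoxyphenoxy)methyl]benzene
Conditions: 1 (6 equiv, excess recovered), 2 (1 equiv), K2CO3 (2.2 equiv), acetone, reflux
Reagents that add atoms: 2-methoxyresorcinol (second molecule of 1) COc1c(O)cccc1O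
Why: Twofold Williamson etherification in which the large excess of the symmetric diol lets each resorcinol ring react once, so one dibromide joins two rings, protects both future 7-OH groups, leaves one phenol per ring and makes every later step two-directional.

**Step 2**
Reactants: 4 1,2,4-trimethoxybenzene
Product: 7 2,3,6-trimethoxyphenol, via aryllithium 5 (not isolated), via arylboronate 6 (not isolated)
Conditions: n-BuLi, THF, 0 °C to rt; B(OMe)3, −78 °C to rt; AcOH, 30% H2O2, 0 °C to rt
Reagents that add atoms: hydrogen peroxide OO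
Why: Directed ortho-metalation at the C–H flanked by two methoxy groups, followed by borylation and oxidative ipso-hydroxylation of the arylboronate.

**Step 3**
Reactants: 7 2,3,6-trimethoxyphenol
Product: 8 2,3,6,6-tetramethoxycyclohexa-2,4-dien-1-one
Conditions: PhI(OAc)2 (1.05 equiv), MeOH, −10 °C, 15 min; NaHCO3 wash; used at once as a cold CH2Cl2 solution
Reagents that add atoms: methanol CO
Why: Hypervalent-iodine oxidative dearomatisation in which methanol adds to a methoxy-bearing ortho carbon (oxocarbenium-stabilised) to give the masked o-benzoquinone; the regioisomeric ortho ketal would lead to the same arylation product.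

**Step 4**
Reactants: 3 1,4-bis[(3-hydroxy-2-methoxyphenoxy)methyl]benzene; 9 acrolein (two molecules are built in); 8 2,3,6,6-tetramethoxycyclohexa-2,4-dien-1-one (two molecules are built in)
Product: 11 1,4-bis{[(3S)-2-hydroxy-3-(3-hydroxy-2,4,5-trimethoxyphenyl)-8-methoxychroman-7-yloxy]methyl}benzene (anomer mixture at C2), via bis-lactol 10 (not isolated)
Conditions: (R)-2-[diphenyl(trimethylsilyloxy)methyl]pyrrolidine (20 mol %), PhCO2H (20 mol %), 9 (2.2 equiv), CH2Cl2, 0 °C; then 8 (2.6 equiv), −20 to 0 °C
Reagents that add atoms: acrolein (second molecule of 9) C=CC=O; 2,3,6,6-tetramethoxycyclohexa-2,4-dien-1-one (second molecule of 8) O=C1C(OC)=C(OC)C=CC1(OC)OC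
Why: Proposed new method: iminium-catalysed Friedel–Crafts conjugate addition ortho to each phenol followed by hemiacetalisation (known for electron-rich phenols and enals) closes both pyran rings, then the same amine turns each lactol aldehyde into its E-enamine, which adds through the unshielded Re face to C5 of dienone 8 (the CH next to the ketal) and loses methanol on rearomatisation, setting both (3S) centres, whose α-branched lactol form resists re-enolisation; the closest known reactions are the organocatalytic α-arylation of aldehydes with quinones and the Michael addition/aromatisation of carbon nucleophiles with masked o-benzoquinones.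

**Step 5**
Reactants: 11 the bis(3-aryl-lactol) from step 4
Product: 12 1,4-bis{[(3S)-3-(3-hydroxy-2,4,5-trimethoxyphenyl)-8-methoxychroman-7-yloxy]methyl}benzene
Conditions: Et3SiH (8 equiv), BF3·OEt2 (4 equiv), CH2Cl2, −78 to −30 °C; the minor meso (3R,3'S) diastereomer is removed by chromatography or crystallisation
Reagents that add atoms: none
Why: Ionic hydrogenation of the lactols through cyclic oxocarbenium ions, run cold with excess silane so that hydride capture outruns loss of the C3 proton, leaves both stereocentres untouched, and removal of the meso isomer upgrades the enantiomeric purity of the (S,S) compound (Horeau effect).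

**Step 6**
Reactants: 12 the (S,S)-bis-isoflavan from step 5
Product: 13 (3S)-3-(3-hydroxy-2,4,5-trimethoxyphenyl)-8-methoxychroman-7-ol (two molecules per molecule of 12)
Conditions: H2 (1 atm), 10% Pd/C, EtOAc–MeOH, rt
Reagents that add atoms: none
Why: Catalytic hydrogenolysis of the two benzylic aryl ether bonds frees both 7-OH groups and gives two molecules of the target, while C3 carries no benzylic heteroatom and is not affected.

**Compound list**
1 | 2-methoxyresorcinol (2-methoxybenzene-1,3-diol) | COc1c(O)cccc1O | starting material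
2 | 1,4-bis(bromomethyl)benzene | BrCc1ccc(CBr)cc1 | starting material
3 | 1,4-bis[(3-hydroxy-2-methoxyphenoxy)methyl]benzene | COc1c(O)cccc1OCc1ccc(COc2cccc(O)c2OC)cc1 | intermediate
4 | 1,2,4-trimethoxybenzene | COc1ccc(OC)c(OC)c1 | starting material
5 | (2,3,6-trimethoxyphenyl)lithium | [Li]c1c(OC)ccc(OC)c1OC | intermediate
6 | dimethyl (2,3,6-trimethoxyphenyl)boronate | COB(OC)c1c(OC)ccc(OC)c1OC | intermediate
7 | 2,3,6-trimethoxyphenol | COc1ccc(OC)c(O)c1OC | intermediate
8 | 2,3,6,6-tetramethoxycyclohexa-2,4-dien-1-one | O=C1C(OC)=C(OC)C=CC1(OC)OC | intermediate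
9 | acrolein | C=CC=O | starting material
10 | 1,4-bis[(2-hydroxy-8-methoxychroman-7-yloxy)methyl]benzene (lactol anomers) | OC1CCc2ccc(OCc3ccc(COc4ccc5CCC(O)Oc5c4OC)cc3)c(OC)c2O1 | intermediate
11 | 1,4-bis{[(3S)-2-hydroxy-3-(3-hydroxy-2,4,5-trimethoxyphenyl)-8-methoxychroman-7-yloxy]methyl}benzene (anomer mixture at C2) | COc1cc([C@H]2C(O)Oc3c(ccc(OCc4ccc(COc5ccc6C[C@@H](c7cc(OC)c(OC)c(O)c7OC)C(O)Oc6c5OC)cc4)c3OC)C2)c(OC)c(O)c1OC | intermediate
12 | 1,4-bis{[(3S)-3-(3-hydroxy-2,4,5-trimethoxyphenyl)-8-methoxychroman-7-yloxy]methyl}benzene | COc1cc([C@H]2COc3c(ccc(OCc4ccc(COc5ccc6C[C@@H](c7cc(OC)c(OC)c(O)c7OC)COc6c5OC)cc4)c3OC)C2)c(OC)c(O)c1OC | intermediate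
13 | (3S)-3-(3-hydroxy-2,4,5-trimethoxyphenyl)-8-methoxychroman-7-ol | COc1cc([C@H]2COc3c(ccc(O)c3OC)C2)c(OC)c(O)c1OC | target

**Step count and risks**
Total steps: 6. Longest linear sequence: 5 (4 → 7 → 8 → 11 → 12 → 13).

Most likely to fail, first: step 4. Both stages are new and must work twice in one molecule. The Friedel–Crafts stage could also go para to the phenol. Dienone 8 can dimerise, react with left-over acrolein, or be held back as a [4+2] adduct with the enamine. The fallback sets out from 3 and replaces steps 4 and 5. Double O-propargylation (propargyl bromide, K2CO3, DMF, rt) gives the bis(propargyl ether) 1,4-bis{[2-methoxy-3-(prop-2-yn-1-yloxy)phenoxy]methyl}benzene F1. Gold-catalysed 6-endo hydroarylation (Ph3PAuNTf2 2 mol %, CH2Cl2, rt) closes both pyran rings at the only free ortho position and gives the bis(2H-chromene) 1,4-bis[(8-methoxy-2H-chromen-7-yloxy)methyl]benzene F2. Its electron-rich styrene carbon C3 is coupled with C5 of 8 under Brønsted acid catalysis (diphenyl phosphate, CH2Cl2, −40 °C to rt). Loss of the C3 proton restores the C3=C4 bond and loss of methanol rearomatises the aryl ring, giving the bis(isoflav-3-ene) 1,4-bis{[3-(3-hydroxy-2,4,5-trimethoxyphenyl)-8-methoxy-2H-chromen-7-yloxy]methyl}benzene F3. Iridium-catalysed asymmetric hydrogenation ([Ir(cod)(PHOX)]BArF, 50 bar H2, CH2Cl2, ligand enantiomer chosen for S) then sets both C3 centres and comes back to the route at 12.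

Second: step 5. The oxocarbenium ion can lose the benzylic C3 proton to a 4H-chromene, which would erode the stereocentre. The fallback sets out from 11. NaBH4 (MeOH, 0 °C) opens both lactols to the bis(phenol–primary alcohol) 1,4-bis{[3-hydroxy-4-[(2S)-3-hydroxy-2-(3-hydroxy-2,4,5-trimethoxyphenyl)propyl]-2-methoxyphenoxy]methyl}benzene F4, in which C3 is no longer next to a carbonyl equivalent. A double Mitsunobu etherification (PPh3, DIAD, THF, 0 °C) then closes both pyran rings through the only phenol that can reach the carbinol and comes back at 12.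

Third: step 1. The statistical mono-etherification may give oligomers, and it leaves the ortho/para choice of the later Friedel–Crafts stage open. The fallback sets out from 1 and 2. Vilsmeier formylation of 1 (POCl3, DMF, then water) gives 2,4-dihydroxy-3-methoxybenzaldehyde F5. Its 2-OH is chelated to the aldehyde, so alkylation with 2 (K2CO3, DMF, 40 °C) takes place only at the 4-OH and gives the bis(salicylaldehyde) 4,4'-[1,4-phenylenebis(methyleneoxy)]bis(2-hydroxy-3-methoxybenzaldehyde) F6. Wittig reaction with Ph3P=CHCHO (toluene, 80 °C) gives the bis(E-enal) F7. Organocatalytic transfer hydrogenation (Hantzsch ester, dibenzylammonium trifluoroacetate, THF) saturates both enals and the hydroxy-aldehydes close to the lactols. This comes back at 10 with the regiochemistry fixed, and the second stage of step 4 follows.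

**Further compounds**
F1 | step 4 | 1,4-bis{[2-methoxy-3-(prop-2-yn-1-yloxy)phenoxy]methyl}benzene | C#CCOc1cccc(OCc2ccc(COc3cccc(OCC#C)c3OC)cc2)c1OC
F2 | step 4 | 1,4-bis[(8-methoxy-2H-chromen-7-yloxy)methyl]benzene | COc1c(OCc2ccc(COc3ccc4C=CCOc4c3OC)cc2)ccc2C=CCOc12
F3 | step 4 | 1,4-bis{[3-(3-hydroxy-2,4,5-trimethoxyphenyl)-8-methoxy-2H-chromen-7-yloxy]methyl}benzene | COc1cc(C2=Cc3ccc(OCc4ccc(COc5ccc6C=C(c7cc(OC)c(OC)c(O)c7OC)COc6c5OC)cc4)c(OC)c3OC2)c(OC)c(O)c1OC
F4 | step 5 | 1,4-bis{[3-hydroxy-4-[(2S)-3-hydroxy-2-(3-hydroxy-2,4,5-trimethoxyphenyl)propyl]-2-methoxyphenoxy]methyl}benzene | COc1cc([C@@H](CO)Cc2ccc(OCc3ccc(COc4ccc(C[C@H](CO)c5cc(OC)c(OC)c(O)c5OC)c(O)c4OC)cc3)c(OC)c2O)c(OC)c(O)c1OC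
F5 | step 1 | 2,4-dihydroxy-3-methoxybenzaldehyde | COc1c(O)ccc(C=O)c1O
F6 | step 1 | 4,4'-[1,4-phenylenebis(methyleneoxy)]bis(2-hydroxy-3-methoxybenzaldehyde) | COc1c(O)c(C=O)ccc1OCc1ccc(COc2ccc(C=O)c(O)c2OC)cc1
F7 | step 1 | (2E,2'E)-3,3'-{1,4-phenylenebis[methyleneoxy(2-hydroxy-3-methoxy-4,1-phenylene)]}bis(prop-2-enal) | COc1c(O)c(/C=C/C=O)ccc1OCc1ccc(COc2ccc(/C=C/C=O)c(O)c2OC)cc1
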